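All runs are calculated with made-up constants, and the scatter is random.

| flask | starting material | protic impurity | catalyst | remark | time |
|---|---|---|---|---|---|
| north | 1 M | 0.36 M | 14 mM | run made earlier |  |
| south-west | 1.6 M | 0.36 M | 14 mM | run made earlier |  |
| south-east | 0.72 M | 0.36 M | 28 mM | run made earlier |  |
| flask | 0.72 M | 0.360 M | 14 mM |  | 15 d |

- north (time / d: target / %, isomer of the product A / %): 1.04: 49.7, 18.0; 1.67: 39.1, 24.8; 2.00: 34.1, 26.6; 3.00: 24.6, 31.8; 5.00: 14.8, 38.2; 8.00: 10.9, 42.6; 12.0: 10.2, 44.6
- south-west (time / d: target / %, isomer of the product A / %): 0.625: 59.0, 13.1; 1.67: 38.6, 25.4; 3.00: 24.7, 32.4; 5.00: 16.2, 39.3; 8.00: 11.2, 43.0; 10.0: 10.1, 44.3; 12.0: 9.6, 43.8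
- south-east (time / d: target / %, isomer of the product A / %): 2.50: 28.2, 29.9; 5.00: 14.0, 37.3; 8.00: 10.2, 41.2; 10.0: 9.9, 42.4; 12.0: 9.4, 43.1

(readings scatter by 0.5 percentage points)

- share of target in target plus isomer of the product A at 2.5 min
- share of target in target plus isomer of the product A at 15 d

- the numbers in the tables scatter by 0.5 percentage points (one standard deviation)

I read this flask at 15 d, later than the last readings of the earlier runs, so I have to bracket its share of target rather than read it. This is the thermodynamic side of kinetic against thermodynamic control; the share at 2.5 min is the kinetic side.

I pool the last reading of each run. The late share, summed target over summed target plus isomer of the product A at 12.0 d, is 18.2%. Pooled the same way at 8.00 d, the share is 20.3%. That is a first ceiling, but the share is falling, so the late share is a tighter one.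

For a floor, I let the fall run on at the same pace, without slowing, until the time of reading. That takes off 1.6 percentage points and leaves 16.6%. I commit to that bracket for this flask. The percent readings of the earlier runs overlap across their different charges.

The forecast gives 94% at the early time and 18.2% at the late one, with a range of 16.8% to 19.5%, on the ground that “the system has plateaued”. Its late number stands at the top edge of my bracket.

The flask gives 95.1% and 17.1%. The late value lies 1.1 points below my late share and above the floor, so it is inside the bracket. The relaxation half-life of starting material and isomer of the product A by the turning of starting material into isomer of the product A alone, both ways together, is 0.489 d, short against 15 d.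

    starting material + protic impurity → quenched substrate (k = 0.0550 L mol⁻¹ h⁻¹)
    starting material ⇌ isomer of the product B (K = 12.0, k = 0.0570 h⁻¹)
    starting material ⇌ target (K = 5.30, k = 1.10 h⁻¹)
    starting material ⇌ isomer of the product A (K = 28.0, k = 0.0570 h⁻¹)

For a neighbouring flask with 0.18 M of starting material, the same reckoning gives the same bracket, 16.6% to 18.2%. The computed share in that neighbouring flask is 16.5%, from 8.46% of target and 42.8% of isomer of the product A, which lies below the floor by 0.10 points.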